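**Plan**
- Feature: ring B of each half is an orsellinic-type ring (ketone on C1, oxygen on C2 and C4, CH3 on C6). One oxidation level below the arene this is a 4-acyl-5-methylcyclohexane-1,3-dione.
- Retrosynthesis: cut ring B bonds C1–C6 (Michael) and C2–C3 (Claisen) in both halves, then the CH2–CO2Me bonds of the two β-ketoesters, then the two aryl–CH2 bonds of the central methylene.
- Forward: two ring A acetophenones are joined through CH2, benzylated and homologated to the bis(β-ketoester). Both B rings are then annulated at once as cyclohexane-1,3-diones and dehydrogenated to resorcinols.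
- Endgame: 4-O-benzylation and 2-O-methylation of ring B, then global hydrogenolysis.
- Stereochemistry: the target has no stereocentre. The four stereocentres that arise in the dione rings are unassigned mixtures and vanish on aromatisation.

Key step: step 4

Assumption: compounds 8, 9 and 10 are handled as mixtures of diastereomers and keto–enol tautomers and are drawn in the keto form with undefined stereocentres; compound 9 is carried into step 5 without separation of isomers.

**Step 1**
Reactants: 1 1-(2,6-dihydroxy-4-methoxyphenyl)ethan-1-one (used in excess); 2 formaldehyde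
Product: 3 bis(3-acetyl-2,4-dihydroxy-6-methoxyphenyl)methane
Conditions: 37% aq. CH2O (1 equiv), 1 (3 equiv), 2% aq. KOH, 0 °C to rt; then 1 M HCl
Reagents that add atoms: formaldehyde (compound 2), C=O
Why: Phenol–formaldehyde condensation (Lederer–Manasse hydroxymethylation, then capture of the ortho-quinone methide by a second phenoxide), in which C3 and C5 of 1 are equivalent so only one regioisomer can form, and the excess of 1 should hold the reaction at the dimer.

**Step 2**
Reactants: 3 bis(3-acetyl-2,4-dihydroxy-6-methoxyphenyl)methane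
Product: 4 bis[3-acetyl-2,4-bis(benzyloxy)-6-methoxyphenyl]methane
Conditions: BnBr (6 equiv), K2CO3 (8 equiv), DMF, 70 °C
Reagents that add atoms: benzyl bromide, BrCc1ccccc1
Why: Williamson ether synthesis in which carbonate in hot DMF breaks the hydrogen bonds to the acetyl groups so that all four phenoxides are O-benzylated, benzyl being chosen because it withstands NaH, NaOMe and carbonate bases and leaves by hydrogenolysis in the last step.

**Step 3**
Reactants: 4 bis[3-acetyl-2,4-bis(benzyloxy)-6-methoxyphenyl]methane; 5 dimethyl carbonate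
Product: 6 bis[2,4-bis(benzyloxy)-6-methoxy-3-(3-methoxy-3-oxopropanoyl)phenyl]methane
Conditions: NaH (6 equiv), (MeO)2CO (excess), THF, reflux; then aq. HCl, 0 °C
Reagents that add atoms: dimethyl carbonate (compound 5), COC(=O)OC
Why: Crossed Claisen condensation of the two methyl ketone enolates with the non-enolisable carbonate, driven by irreversible formation of the β-ketoester enolate and H2, while the di-ortho-substituted aryl ketones cannot self-condense.

**Step 4**
Reactants: 6 bis[2,4-bis(benzyloxy)-6-methoxy-3-(3-methoxy-3-oxopropanoyl)phenyl]methane; 7 (E)-pent-3-en-2-one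
Product: 9 bis{2,4-bis(benzyloxy)-6-methoxy-3-[(6-methyl-2,4-dioxocyclohexyl)carbonyl]phenyl}methane (diastereomer/tautomer mixture), via bis-Michael adduct 8 (not isolated)
Conditions: 7 (2.5 equiv), NaOMe (3 equiv), MeOH–THF, rt then reflux; then aq. HCl
Reagents that add atoms: (E)-pent-3-en-2-one (compound 7), C/C=C/C(C)=O
Why: Methoxide generates the doubly stabilised carbanion of each aroylacetate, which adds reversibly to C4 of 7 (ring B bond C1–C6); proton transfer then gives a small equilibrium amount of the terminal methyl ketone enolate, which acylates at the methyl ester (ring B bond C2–C3) and expels methoxide. The closest known reaction type is the Michael–Claisen annulation of malonates or acetoacetates with enones or enoates to dihydroorsellinates. Each of the two rings closes in a 6-(enolendo)-exo-trig mode, since the ketone carbon of the enolate ends up inside the new ring. The new stereocentres (C4 and C5 of each dione ring) are controlled only by the thermodynamic preference of the epimerisable C4 for the trans arrangement, which is immaterial because all four are removed in step 5. The step needs Claisen closure onto the ester in preference to aldol closure onto the aryl ketone or retro-Claisen loss of the aroyl group: the carbonyl flanked by two ortho-benzyloxy groups is twisted out of the arene plane and shielded on both faces, so addition to it should be slow and reversible, whereas acylation at the ester is made irreversible by deprotonation of the product to the vinylogous carboxylate of the cyclohexane-1,3-dione. Carbon 1,4-addition rather than 1,2- or O-addition follows from the soft, stabilised carbanion and the reversibility of the alternatives.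

**Step 5**
Reactants: 9 bis{2,4-bis(benzyloxy)-6-methoxy-3-[(6-methyl-2,4-dioxocyclohexyl)carbonyl]phenyl}methane
Product: 11 bis[2,4-bis(benzyloxy)-3-(2,4-dihydroxy-6-methylbenzoyl)-6-methoxyphenyl]methane, via bis(2-bromo-1,3-dione) 10 (not isolated)
Conditions: Br2 (2.0 equiv), DMF, 0 °C, then 70 °C
Reagents that add atoms: none
Why: Halogenation–dehydrohalogenation aromatisation of a cyclohexane-1,3-dione, in which the enolised dione should be brominated at the carbon between the ring carbonyls at 0 °C far faster than any arene position, and on warming bromine migration, loss of HBr and enolisation give the resorcinol and erase all ring stereocentres.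

**Step 6**
Reactants: 11 bis[2,4-bis(benzyloxy)-3-(2,4-dihydroxy-6-methylbenzoyl)-6-methoxyphenyl]methane
Product: 12 bis{2,4-bis(benzyloxy)-3-[4-(benzyloxy)-2-hydroxy-6-methylbenzoyl]-6-methoxyphenyl}methane
Conditions: BnBr (2.1 equiv), K2CO3 (2.5 equiv), acetone, reflux
Reagents that add atoms: benzyl bromide, BrCc1ccccc1
Why: Chemoselective Williamson etherification, since the 4-OH para to the carbonyl is the more acidic and unhindered phenol whereas the 2-OH is held in a hydrogen bond to the ketone and should stay free under mild carbonate conditions.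

**Step 7**
Reactants: 12 bis{2,4-bis(benzyloxy)-3-[4-(benzyloxy)-2-hydroxy-6-methylbenzoyl]-6-methoxyphenyl}methane
Product: 13 bis{2,4-bis(benzyloxy)-3-[4-(benzyloxy)-2-methoxy-6-methylbenzoyl]-6-methoxyphenyl}methane
Conditions: MeI (excess), K2CO3, DMF, 50 °C
Reagents that add atoms: iodomethane, CI
Why: Williamson O-methylation of the only remaining free hydroxyl on each ring B, the chelated ortho-OH, which should react once the hydrogen bond is broken in warm DMF with excess MeI.

**Step 8**
Reactants: 13 bis{2,4-bis(benzyloxy)-3-[4-(benzyloxy)-2-methoxy-6-methylbenzoyl]-6-methoxyphenyl}methane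
Product: 14 digriseophene A
Conditions: H2 (1 atm), 10% Pd/C, EtOAc–MeOH, rt
Reagents that add atoms: none
Why: Heterogeneous catalytic hydrogenolysis of all six aryl benzyl ethers, under which the methyl ethers, the diarylmethane and the tetra-ortho-substituted, twisted benzophenone carbonyls should not be reduced.

**Compound list**
1 | 1-(2,6-dihydroxy-4-methoxyphenyl)ethan-1-one (2',6'-dihydroxy-4'-methoxyacetophenone) | CC(=O)c1c(O)cc(OC)cc1O | starting material
2 | formaldehyde (37% aqueous solution) | C=O | starting material
3 | bis(3-acetyl-2,4-dihydroxy-6-methoxyphenyl)methane | CC(=O)c1c(O)cc(OC)c(Cc2c(OC)cc(O)c(C(C)=O)c2O)c1O | intermediate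
4 | bis[3-acetyl-2,4-bis(benzyloxy)-6-methoxyphenyl]methane | CC(=O)c1c(OCc2ccccc2)cc(OC)c(Cc2c(OC)cc(OCc3ccccc3)c(C(C)=O)c2OCc2ccccc2)c1OCc1ccccc1 | intermediate
5 | dimethyl carbonate | COC(=O)OC | starting material
6 | bis[2,4-bis(benzyloxy)-6-methoxy-3-(3-methoxy-3-oxopropanoyl)phenyl]methane (methylene-bridged bis(β-ketoester)) | COC(=O)CC(=O)c1c(OCc2ccccc2)cc(OC)c(Cc2c(OC)cc(OCc3ccccc3)c(C(=O)CC(=O)OC)c2OCc2ccccc2)c1OCc1ccccc1 | intermediate
7 | (E)-pent-3-en-2-one | C/C=C/C(C)=O | starting material
8 | bis{2,4-bis(benzyloxy)-6-methoxy-3-[2-(methoxycarbonyl)-3-methyl-5-oxohexanoyl]phenyl}methane (bis-Michael adduct, formed in the flask, stereocentres undefined) | COC(=O)C(C(C)CC(C)=O)C(=O)c1c(OCc2ccccc2)cc(OC)c(Cc2c(OC)cc(OCc3ccccc3)c(C(=O)C(C(C)CC(C)=O)C(=O)OC)c2OCc2ccccc2)c1OCc1ccccc1 | intermediate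
9 | bis{2,4-bis(benzyloxy)-6-methoxy-3-[(6-methyl-2,4-dioxocyclohexyl)carbonyl]phenyl}methane (stereocentres undefined, enol mixture) | CC1CC(=O)CC(=O)C1C(=O)c1c(OCc2ccccc2)cc(OC)c(Cc2c(OC)cc(OCc3ccccc3)c(C(=O)C3C(C)CC(=O)CC3=O)c2OCc2ccccc2)c1OCc1ccccc1 | intermediate
10 | bis{2,4-bis(benzyloxy)-3-[(3-bromo-6-methyl-2,4-dioxocyclohexyl)carbonyl]-6-methoxyphenyl}methane (formed in the flask, stereocentres undefined) | CC1CC(=O)C(Br)C(=O)C1C(=O)c1c(OCc2ccccc2)cc(OC)c(Cc2c(OC)cc(OCc3ccccc3)c(C(=O)C3C(C)CC(=O)C(Br)C3=O)c2OCc2ccccc2)c1OCc1ccccc1 | intermediate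
11 | bis[2,4-bis(benzyloxy)-3-(2,4-dihydroxy-6-methylbenzoyl)-6-methoxyphenyl]methane | Cc1cc(O)cc(O)c1C(=O)c1c(OCc2ccccc2)cc(OC)c(Cc2c(OC)cc(OCc3ccccc3)c(C(=O)c3c(C)cc(O)cc3O)c2OCc2ccccc2)c1OCc1ccccc1 | intermediate
12 | bis{2,4-bis(benzyloxy)-3-[4-(benzyloxy)-2-hydroxy-6-methylbenzoyl]-6-methoxyphenyl}methane | Cc1cc(OCc2ccccc2)cc(O)c1C(=O)c1c(OCc2ccccc2)cc(OC)c(Cc2c(OC)cc(OCc3ccccc3)c(C(=O)c3c(C)cc(OCc4ccccc4)cc3O)c2OCc2ccccc2)c1OCc1ccccc1 | intermediate
13 | bis{2,4-bis(benzyloxy)-3-[4-(benzyloxy)-2-methoxy-6-methylbenzoyl]-6-methoxyphenyl}methane | Cc1cc(OCc2ccccc2)cc(OC)c1C(=O)c1c(OCc2ccccc2)cc(OC)c(Cc2c(OC)cc(OCc3ccccc3)c(C(=O)c3c(C)cc(OCc4ccccc4)cc3OC)c2OCc2ccccc2)c1OCc1ccccc1 | intermediate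
14 | digriseophene A, bis[2,4-dihydroxy-3-(4-hydroxy-2-methoxy-6-methylbenzoyl)-6-methoxyphenyl]methane (achiral) | COc1cc(O)c(C(=O)c2c(C)cc(O)cc2OC)c(O)c1Cc1c(OC)cc(O)c(C(=O)c2c(C)cc(O)cc2OC)c1O | target

**Step count**
Total steps: 8. Longest linear sequence: 8 steps (1 to 14); the route is fully linear, with both halves elaborated simultaneously.

**Steps most likely to fail**

Step 4 (key step). The methyl ketone enolate may close by aldol addition onto the aryl ketone, or methoxide may cleave the aroyl group by retro-Claisen fragmentation. The ester may also be too deactivated to be acylated, because it sits next to the deprotonated ketoester carbon. The fallback sets out from 4 and comes back at 9; it transposes the annulation so that the ester to be attacked is remote from the acidic carbon. Double Claisen condensation of 4 with ethyl acetate (NaH, THF, reflux) should give bis[2,4-bis(benzyloxy)-6-methoxy-3-(3-oxobutanoyl)phenyl]methane F1. With NaOMe in MeOH and methyl (E)-but-2-enoate, the diketone carbanion should add to the crotonate to give bis{3-[2-acetyl-5-methoxy-3-methyl-5-oxopentanoyl]-2,4-bis(benzyloxy)-6-methoxyphenyl}methane F2, which is not isolated. Its acetyl enolate then closes onto the ester, as in the classical acetoacetate–crotonate route to dihydroorsellinates, and gives 9 with the same C1–C6 Michael bond.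

Step 5. Electrophilic bromine may be transferred to the free C5–H of ring A or to the newly formed resorcinol rings instead of being lost cleanly as HBr, and the HBr released may cleave benzyl ethers ortho to the ketones. The fallback sets out from 6 and comes back at 11; it builds ring B directly at the arene oxidation level. Michael addition of the bis(β-ketoester) carbanions to pent-3-yn-2-one (CC#CC(C)=O; NaOMe, MeOH–THF, 0 °C to reflux) should give bis{2,4-bis(benzyloxy)-6-methoxy-3-[2-(methoxycarbonyl)-3-methyl-5-oxohex-3-enoyl]phenyl}methane F3, which is not isolated and whose alkene geometry equilibrates through the dienolate. The same Claisen closure onto the ester, followed by enolisation, gives 11 without any oxidant.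

Step 1. Condensation with formaldehyde may run on to trimers and higher oligomers, since each ring of the dimer keeps one nucleophilic position. The fallback sets out from 1 and comes back at 3; it separates the two C–C bond formations. A Mannich reaction of 1 with aqueous dimethylamine and formaldehyde (1 equiv each, EtOH, rt) should give 1-{3-[(dimethylamino)methyl]-2,6-dihydroxy-4-methoxyphenyl}ethan-1-one F4. Heating F4 with a second equivalent of 1 (dioxane, reflux) expels dimethylamine through the ortho-quinone methide, which is captured by 1 to give 3.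

**Further compounds**
F1 | step 4 | bis[2,4-bis(benzyloxy)-6-methoxy-3-(3-oxobutanoyl)phenyl]methane | CC(=O)CC(=O)c1c(OCc2ccccc2)cc(OC)c(Cc2c(OC)cc(OCc3ccccc3)c(C(=O)CC(C)=O)c2OCc2ccccc2)c1OCc1ccccc1
F2 | step 4 | bis{3-[2-acetyl-5-methoxy-3-methyl-5-oxopentanoyl]-2,4-bis(benzyloxy)-6-methoxyphenyl}methane (stereocentres undefined) | COC(=O)CC(C)C(C(C)=O)C(=O)c1c(OCc2ccccc2)cc(OC)c(Cc2c(OC)cc(OCc3ccccc3)c(C(=O)C(C(C)=O)C(C)CC(=O)OC)c2OCc2ccccc2)c1OCc1ccccc1
F3 | step 5 | bis{2,4-bis(benzyloxy)-6-methoxy-3-[2-(methoxycarbonyl)-3-methyl-5-oxohex-3-enoyl]phenyl}methane (alkene geometry undefined, equilibrating) | COC(=O)C(C(C)=CC(C)=O)C(=O)c1c(OCc2ccccc2)cc(OC)c(Cc2c(OC)cc(OCc3ccccc3)c(C(=O)C(C(C)=CC(C)=O)C(=O)OC)c2OCc2ccccc2)c1OCc1ccccc1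
F4 | step 1 | 1-{3-[(dimethylamino)methyl]-2,6-dihydroxy-4-methoxyphenyl}ethan-1-one | CC(=O)c1c(O)cc(OC)c(CN(C)C)c1O
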